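**Retrosynthetic overview**
- Target ⇒ its tri-O-methyl ether. The three aryl methyl ethers are cleaved last, in the same flask as the step before.
- The two ring A–CH2 bonds (C2, C6) ⇒ two ring A O–CH2 ether bonds (O3, O5). Each benzyl group is first tied to ring A through oxygen, then moved from O to C by a new catalytic double O-to-C transposition.
- Key disconnection: those two C–O bonds ⇒ 5-bromoresorcinol + 2 × 4-methoxybenzyl chloride. This union joins rings A, B and C and fixes two benzyl groups per core, one per oxygen.
- Ring A–CH2CH2–ring D ⇒ the aryl bromide + 4-methoxystyrene (hydroboration, then B-alkyl Suzuki-Miyaura coupling).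
- No ring is formed. All four benzene rings are bought and joined in the order A + B + C, then D.

Assumption: the target has no stereocentre and is achiral, so there is no enantiomer to choose and no step has to set configuration.

Ring A numbering used below: C1 carries the CH2CH2 chain, C2 and C6 the benzyl groups, C3 and C5 oxygen, C4 hydrogen.

**Step 1**
Reactants: 1 5-bromobenzene-1,3-diol (5-bromoresorcinol); 2 4-methoxybenzyl chloride (2.2 equiv)
Product: 4 1-bromo-3,5-bis[(4-methoxybenzyl)oxy]benzene, via monoether 3 (not isolated)
Conditions: K2CO3 (3 equiv), DMF, 60 °C, 6 h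
Reagents that add atoms: 4-methoxybenzyl chloride (2), COc1ccc(CCl)cc1
Why: Double Williamson ether synthesis (SN2) in which K2CO3/DMF alkylates the two phenoxide oxygens of the electron-poor bromoresorcinol rather than carbon, and these two C–O bonds join rings A, B and C, protect the phenols for step 2, and place exactly one latent benzyl group on each oxygen; no stereocentre is formed.

**Step 2**
Reactants: 5 4-methoxystyrene (1.3 equiv); 6 9-borabicyclo[3.3.1]nonane (9-BBN, 0.5 M in THF, 1.4 equiv); 4 1-bromo-3,5-bis[(4-methoxybenzyl)oxy]benzene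
Product: 8 1-[2-(4-methoxyphenyl)ethyl]-3,5-bis[(4-methoxybenzyl)oxy]benzene, via alkylborane 7 (not isolated)
Conditions: 5, 6, THF, 0 °C to rt, 6 h; then 4, PdCl2(dppf) (5 mol%), K3PO4 (3 M aq, 3 equiv), THF/DMF, 60 °C, 12 h
Reagents that add atoms: 4-methoxystyrene (5), C=Cc1ccc(OC)cc1
Why: Anti-Markovnikov hydroboration followed by B-alkyl Suzuki-Miyaura coupling, in which 9-BBN adds almost only to the terminal carbon of the styrene, the wide bite angle of dppf favours reductive elimination over beta-hydride elimination, and aryl PMB ethers are inert to aqueous base and zerovalent palladium, so the saturated bridge forms with no hydrogenation that would strip the ethers; no stereocentre is formed.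

**Step 3**
Reactants: 8 1-[2-(4-methoxyphenyl)ethyl]-3,5-bis[(4-methoxybenzyl)oxy]benzene
Product: 11 4,6-bis(4-hydroxybenzyl)-5-[2-(4-hydroxyphenyl)ethyl]benzene-1,3-diol, via mono-shifted phenol 9 (not isolated), via doubly shifted trimethyl ether 10 (not isolated)
Conditions: Tf2NH (bis(trifluoromethanesulfonyl)imide, 10 mol%), dry CH2Cl2 (0.01 M), −20 °C to rt, 2 h; then BBr3 (10 equiv), −78 °C to rt, 12 h; H2O quench, under N2
Reagents that add atoms: none
Why: Proposed new method: a catalytic, twofold, regioconvergent O-to-C transposition of a resorcinol bis(4-methoxybenzyl) ether, in which Tf2NH protonates an ether oxygen and the C–O bond ionises to a 4-methoxybenzyl cation held in a cation-π contact pair over the ring it has just left (by far the best π-nucleophile present and, at 0.01 M, the only one within reach); the pair collapses at C2 (ortho delivery) or C6 (para delivery), both wanted sites, while C4 between the two oxygens is the position that 5-alkylresorcinol ethers are known to avoid in bromination and formylation; loss of the proton returns the catalyst, the second ether repeats the event through 9, and the count stays at two benzyl groups per core because each was tied on by its own C–O bond in step 1; BBr3 added to the same CH2Cl2 solution then cleaves the three aryl methyl ethers of 10 (standard Lewis-acid ether cleavage), and its complexation to the anisyl oxygens and borylation of the resorcinol oxygens switch off retro-Friedel-Crafts loss of the new benzyl groups; the closest known reaction types are the acid-catalysed benzyl aryl ether rearrangement to ortho-benzylphenols and the catalytic-acid transfer of PMB groups from ethers to 1,3-dimethoxybenzene as scavenger, neither of which has been shown as a planned double transposition that builds a 2,6-dibenzylated bibenzyl; no stereocentre is formed.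

**Compound list**
1 | 5-bromobenzene-1,3-diol (5-bromoresorcinol) | Oc1cc(O)cc(Br)c1 | starting material
2 | 4-methoxybenzyl chloride | COc1ccc(CCl)cc1 | starting material
3 | 3-bromo-5-[(4-methoxybenzyl)oxy]phenol | COc1ccc(COc2cc(O)cc(Br)c2)cc1 | intermediate
4 | 1-bromo-3,5-bis[(4-methoxybenzyl)oxy]benzene | COc1ccc(COc2cc(Br)cc(OCc3ccc(OC)cc3)c2)cc1 | intermediate
5 | 4-methoxystyrene | C=Cc1ccc(OC)cc1 | starting material
6 | 9-borabicyclo[3.3.1]nonane (9-BBN) | B1C2CCCC1CCC2 | starting material
7 | 9-[2-(4-methoxyphenyl)ethyl]-9-borabicyclo[3.3.1]nonane | COc1ccc(CCB2C3CCCC2CCC3)cc1 | intermediate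
8 | 1-[2-(4-methoxyphenyl)ethyl]-3,5-bis[(4-methoxybenzyl)oxy]benzene | COc1ccc(CCc2cc(OCc3ccc(OC)cc3)cc(OCc3ccc(OC)cc3)c2)cc1 | intermediate
9 | 2-(4-methoxybenzyl)-5-[(4-methoxybenzyl)oxy]-3-[2-(4-methoxyphenyl)ethyl]phenol | COc1ccc(CCc2cc(OCc3ccc(OC)cc3)cc(O)c2Cc2ccc(OC)cc2)cc1 | intermediate
10 | 4,6-bis(4-methoxybenzyl)-5-[2-(4-methoxyphenyl)ethyl]benzene-1,3-diol | COc1ccc(CCc2c(Cc3ccc(OC)cc3)c(O)cc(O)c2Cc2ccc(OC)cc2)cc1 | intermediate
11 | 4,6-bis(4-hydroxybenzyl)-5-[2-(4-hydroxyphenyl)ethyl]benzene-1,3-diol (CNP0326726.0, achiral) | Oc1ccc(CCc2c(Cc3ccc(O)cc3)c(O)cc(O)c2Cc2ccc(O)cc2)cc1 | target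

**Total step count:** 3. **Longest linear sequence:** 3 (1 to 4 to 8 to 11).

**Steps most likely to fail**

Most at risk is step 3, the new transposition.
- Risk: the 4-methoxybenzyl cation may leave the contact pair. That would give crossover products (cores with one or three benzyl groups), attack at C4, or oligomers.
- The fallback uses only known reactions. It sets out from 8 (with 2 as the benzyl source) and comes back to the route at 10.
- Electrophilic dibromination of 8 (NBS, 2.05 equiv, MeCN, 0 °C, dark) goes to the two positions para to oxygen. It gives 2,4-dibromo-3-[2-(4-methoxyphenyl)ethyl]-1,5-bis[(4-methoxybenzyl)oxy]benzene F1.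
- Zinc insertion into 2 (Zn dust, LiCl, THF, rt) gives 4-methoxybenzylzinc chloride F2.
- A double Negishi coupling of F1 with F2 (Pd(OAc)2, SPhos, THF, 60 °C) gives 2,4-bis(4-methoxybenzyl)-3-[2-(4-methoxyphenyl)ethyl]-1,5-bis[(4-methoxybenzyl)oxy]benzene F3.
- Hydrogenolysis (H2, Pd/C, EtOAc/EtOH, rt) removes only the two oxygen-bound benzyl groups and delivers 10. Here 10 is isolated and then demethylated with BBr3 as in the second stage of step 3.

Second is step 2.
- Risk: slow transmetalation of the alkylborane, protodeboronation or beta-hydride elimination would return 4-ethylanisole and the reduced arene.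
- The fallback sets out from 4 and 5 and comes back at 8.
- A Mizoroki-Heck coupling (Pd(OAc)2, P(o-tol)3, K2CO3, DMF, 110 °C) gives (E)-1-[2-(4-methoxyphenyl)ethenyl]-3,5-bis[(4-methoxybenzyl)oxy]benzene F4.
- The alkene of F4 is then saturated with H2 over pyridine-poisoned Pd/C (MeOH/dioxane, rt) to give 8. These conditions are known to spare phenolic PMB ethers.

Third is step 1.
- Risk: the ambident resorcinolate can be benzylated on carbon, and aged 4-methoxybenzyl chloride self-condenses.
- The fallback sets out from 1 and comes back at 4.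
- A double Mitsunobu etherification with 4-methoxybenzyl alcohol (COc1ccc(CO)cc1, 2.4 equiv), PPh3 and DIAD in THF (0 °C to rt) forms the same two C–O bonds. It is a redox dehydration with no free phenoxide and no benzyl halide.
- This fallback makes no compound outside the list (F0).

**Further compounds**
F1 | step 3 | 2,4-dibromo-3-[2-(4-methoxyphenyl)ethyl]-1,5-bis[(4-methoxybenzyl)oxy]benzene | COc1ccc(CCc2c(Br)c(OCc3ccc(OC)cc3)cc(OCc3ccc(OC)cc3)c2Br)cc1
F2 | step 3 | 4-methoxybenzylzinc chloride | COc1ccc(C[Zn]Cl)cc1
F3 | step 3 | 2,4-bis(4-methoxybenzyl)-3-[2-(4-methoxyphenyl)ethyl]-1,5-bis[(4-methoxybenzyl)oxy]benzene | COc1ccc(CCc2c(Cc3ccc(OC)cc3)c(OCc3ccc(OC)cc3)cc(OCc3ccc(OC)cc3)c2Cc2ccc(OC)cc2)cc1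
F4 | step 2 | (E)-1-[2-(4-methoxyphenyl)ethenyl]-3,5-bis[(4-methoxybenzyl)oxy]benzene | COc1ccc(/C=C/c2cc(OCc3ccc(OC)cc3)cc(OCc3ccc(OC)cc3)c2)cc1
F0 | step 1 | none | none
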